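**Retrosynthetic overview**
1. 21 ⇐ 19 (BCl3 removal of the isopropyl group) ⇐ 18 (O-methylation). Both ring A bromines of 18 come from bromination plus ipso-bromodecarboxylation of salicylic acid 16.
2. 16 ⇐ salicylate 15 ⇐ cyclohexenone ester 14 (dehydrogenation) ⇐ keto aldehyde 12 (intramolecular aldol condensation).
3. Key C–C disconnection: 12 ⇐ aryloxy β-keto ester 10 + acrolein 11 (intermolecular Michael addition).
4. 10 ⇐ aryloxyacetic acid 7 + potassium ethyl malonate 8 (decarboxylative Claisen). 7 ⇐ phenol 4 + ethyl bromoacetate 5. 4 ⇐ 2-isopropoxyphenol 1 (tribromination).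
5. Ring order: ring B (tribromo ring) is bought as an arene and brominated first. Ring A (methoxy ring) is then built on its oxygen, closed in step 6 and aromatised in step 7, so no metal-mediated C–O coupling meets the C–Br bonds.

Assumption: the SMILES holds no stereocentre and the diaryl ether axis rotates freely, so the target is achiral and there is no enantiomer to select.

**Route**

Step 1
Reactants: 1 2-isopropoxyphenol
Product: 4 2,3,4-tribromo-6-isopropoxyphenol, via 4-bromo-2-isopropoxyphenol 2 (not isolated), via 2,4-dibromo-6-isopropoxyphenol 3 (not isolated)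
Conditions: Br2 (3.1 equiv), NaOAc (3.3 equiv), AcOH, 10 → 45 °C, dark; aq NaHSO3; recrystallise
Reagents that add atoms: bromine, BrBr
Why: Electrophilic aromatic bromination in which the free OH places the first two bromines para and then ortho to itself and the isopropoxy group places the third one para to itself (the pattern known from guaiacol), while the bulky isopropyl group shields the last free C–H and NaOAc traps HBr so that the ether survives.

Step 2
Reactants: 4 2,3,4-tribromo-6-isopropoxyphenol; 5 ethyl bromoacetate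
Product: 6 ethyl 2-(2,3,4-tribromo-6-isopropoxyphenoxy)acetate
Conditions: K2CO3 (2 equiv), DMF, 25 → 50 °C
Reagents that add atoms: none
Why: Williamson ether synthesis in which the acidic, hindered phenoxide is still a good SN2 partner for the unhindered activated primary bromide, and no aryl bromide is touched.

Step 3
Reactants: 6 ethyl 2-(2,3,4-tribromo-6-isopropoxyphenoxy)acetate
Product: 7 2-(2,3,4-tribromo-6-isopropoxyphenoxy)acetic acid
Conditions: LiOH·H2O (3 equiv), THF–H2O 3:1, 25 °C; then 1 M HCl
Reagents that add atoms: lithium hydroxide, [Li+].[OH-]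
Why: Ester saponification under mild conditions that leave the aryl bromides and both ethers untouched.

Step 4
Reactants: 7 2-(2,3,4-tribromo-6-isopropoxyphenoxy)acetic acid; 8 potassium ethyl malonate
Product: 10 ethyl 3-oxo-4-(2,3,4-tribromo-6-isopropoxyphenoxy)butanoate, via acyl imidazolide 9 (not isolated)
Conditions: CDI (1.2 equiv), THF, 25 °C; then 8 (2 equiv), MgCl2 (2.5 equiv), Et3N (3 equiv), MeCN, 25 → 40 °C; 1 M HCl
Reagents that add atoms: 1,1'-carbonyldiimidazole, O=C(n1ccnc1)n1ccnc1 (its imidazolyl group stays only in 9)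
Why: Masamune–Brooks decarboxylative Claisen condensation in which the acyl imidazolide acylates the magnesium enolate of the malonate half ester made in the flask and loss of CO2 makes the C-acylation irreversible, under conditions far too mild to metalate the bromoarene.

Step 5
Reactants: 10 ethyl 3-oxo-4-(2,3,4-tribromo-6-isopropoxyphenoxy)butanoate; 11 acrolein
Product: 12 ethyl 5-oxo-2-[2-(2,3,4-tribromo-6-isopropoxyphenoxy)acetyl]pentanoate (racemic)
Conditions: 11 (1.05 equiv, freshly distilled, slow addition), KOt-Bu (5 mol %), t-BuOH–THF 1:1, 0 °C; AcOH quench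
Reagents that add atoms: none
Why: Intermolecular Michael addition, the key C–C bond formation, in which the soft doubly stabilised C2 enolate of 10 adds 1,4 to acrolein under catalytic base and joins the ring B fragment to the three-carbon fragment, the new C2 stereocentre being formed racemic and erased in step 7.

Step 6
Reactants: 12 ethyl 5-oxo-2-[2-(2,3,4-tribromo-6-isopropoxyphenoxy)acetyl]pentanoate (racemic)
Product: 14 ethyl 2-oxo-3-(2,3,4-tribromo-6-isopropoxyphenoxy)cyclohex-3-ene-1-carboxylate (racemic), via ketol 13 (not isolated)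
Conditions: TsOH·H2O (20 mol %), toluene, 80 °C
Reagents that add atoms: none
Why: Intramolecular aldol condensation (the ring-closing half of a Robinson-type annulation) in which only the aryloxy-bearing α' carbon can reach the aldehyde through a six-membered ring, reversible hemiacetal side equilibria drain into the conjugated enone, and the uncontrolled stereocentres of 13 and 14 vanish on dehydration and in step 7.

Step 7
Reactants: 14 ethyl 2-oxo-3-(2,3,4-tribromo-6-isopropoxyphenoxy)cyclohex-3-ene-1-carboxylate (racemic)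
Product: 15 ethyl 2-hydroxy-3-(2,3,4-tribromo-6-isopropoxyphenoxy)benzoate
Conditions: DDQ (1.2 equiv), 1,4-dioxane, 80 °C
Reagents that add atoms: none
Why: DDQ dehydrogenation in which the strongly enolised β-keto ester is a cyclohexa-1,3-dienol that loses hydride and a proton to gain aromaticity, which removes the last stereocentre and gives the hydrogen-bonded salicylate.

Step 8
Reactants: 15 ethyl 2-hydroxy-3-(2,3,4-tribromo-6-isopropoxyphenoxy)benzoate
Product: 16 2-hydroxy-3-(2,3,4-tribromo-6-isopropoxyphenoxy)benzoic acid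
Conditions: NaOH (5 equiv), EtOH–H2O 4:1, 70 °C; then 2 M HCl
Reagents that add atoms: sodium hydroxide, [Na+].[OH-]
Why: Ester saponification, run warm because the salicylate phenoxide slows attack, with an unactivated bromoarene and a diaryl ether that do not undergo substitution by hydroxide.

Step 9
Reactants: 16 2-hydroxy-3-(2,3,4-tribromo-6-isopropoxyphenoxy)benzoic acid
Product: 18 2,4-dibromo-6-(2,3,4-tribromo-6-isopropoxyphenoxy)phenol, via 5-bromo acid 17 (not isolated)
Conditions: Br2 (2.1 equiv), NaOAc (4 equiv), AcOH–H2O 9:1, 25 → 40 °C; aq NaHSO3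
Reagents that add atoms: bromine, BrBr
Why: Electrophilic bromination para to the OH followed by ipso-bromodecarboxylation at the carboxyl-bearing ortho carbon (the reaction that turns salicylic acid into tribromophenol), so both ring A bromines land only ortho and para to the OH while the thrice brominated ring B is too deactivated to compete.

Step 10
Reactants: 18 2,4-dibromo-6-(2,3,4-tribromo-6-isopropoxyphenoxy)phenol
Product: 19 1,2,3-tribromo-4-(3,5-dibromo-2-methoxyphenoxy)-5-isopropoxybenzene
Conditions: MeI (2 equiv), K2CO3 (2 equiv), DMF, 25 → 40 °C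
Reagents that add atoms: iodomethane, CI
Why: Williamson O-methylation of the only free, acidic phenol with the smallest possible electrophile, which tolerates the two flanking ortho groups.

Step 11
Reactants: 19 1,2,3-tribromo-4-(3,5-dibromo-2-methoxyphenoxy)-5-isopropoxybenzene
Product: 21 3,4,5-tribromo-2-(3,5-dibromo-2-methoxyphenoxy)phenol, via aryloxydichloroborane 20 (not isolated)
Conditions: BCl3 (1 M in CH2Cl2, 2.5 equiv), CH2Cl2, −78 → 0 °C; then H2O
Reagents that add atoms: boron trichloride, ClB(Cl)Cl (its BCl2 group stays only in 20)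
Why: Lewis acid ether cleavage in which BCl3 ionises the secondary isopropyl–oxygen bond far faster than it can demethylate the methyl ether at or below 0 °C, and hydrolysis of 20 releases the achiral target, which has no stereocentre to set.

**Compound list**

| No. | Name | SMILES | Role |
|---|---|---|---|
| 1 | 2-isopropoxyphenol | CC(C)Oc1ccccc1O | starting material |
| 2 | 4-bromo-2-isopropoxyphenol | CC(C)Oc1cc(Br)ccc1O | intermediate |
| 3 | 2,4-dibromo-6-isopropoxyphenol | CC(C)Oc1cc(Br)cc(Br)c1O | intermediate |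
| 4 | 2,3,4-tribromo-6-isopropoxyphenol | CC(C)Oc1cc(Br)c(Br)c(Br)c1O | intermediate |
| 5 | ethyl bromoacetate | CCOC(=O)CBr | starting material |
| 6 | ethyl 2-(2,3,4-tribromo-6-isopropoxyphenoxy)acetate | CCOC(=O)COc1c(OC(C)C)cc(Br)c(Br)c1Br | intermediate |
| 7 | 2-(2,3,4-tribromo-6-isopropoxyphenoxy)acetic acid | OC(=O)COc1c(OC(C)C)cc(Br)c(Br)c1Br | intermediate |
| 8 | potassium ethyl malonate | CCOC(=O)CC(=O)[O-].[K+] | starting material |
| 9 | 1-(imidazol-1-yl)-2-(2,3,4-tribromo-6-isopropoxyphenoxy)ethanone | O=C(COc1c(OC(C)C)cc(Br)c(Br)c1Br)n1ccnc1 | intermediate |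
| 10 | ethyl 3-oxo-4-(2,3,4-tribromo-6-isopropoxyphenoxy)butanoate | CCOC(=O)CC(=O)COc1c(OC(C)C)cc(Br)c(Br)c1Br | intermediate |
| 11 | acrolein | C=CC=O | starting material |
| 12 | ethyl 5-oxo-2-[2-(2,3,4-tribromo-6-isopropoxyphenoxy)acetyl]pentanoate (racemic) | CCOC(=O)C(CCC=O)C(=O)COc1c(OC(C)C)cc(Br)c(Br)c1Br | intermediate |
| 13 | ethyl 4-hydroxy-2-oxo-3-(2,3,4-tribromo-6-isopropoxyphenoxy)cyclohexane-1-carboxylate (racemic diastereomer mixture) | CCOC(=O)C1CCC(O)C(Oc2c(OC(C)C)cc(Br)c(Br)c2Br)C1=O | intermediate |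
| 14 | ethyl 2-oxo-3-(2,3,4-tribromo-6-isopropoxyphenoxy)cyclohex-3-ene-1-carboxylate (racemic) | CCOC(=O)C1CCC=C(Oc2c(OC(C)C)cc(Br)c(Br)c2Br)C1=O | intermediate |
| 15 | ethyl 2-hydroxy-3-(2,3,4-tribromo-6-isopropoxyphenoxy)benzoate | CCOC(=O)c1cccc(Oc2c(OC(C)C)cc(Br)c(Br)c2Br)c1O | intermediate |
| 16 | 2-hydroxy-3-(2,3,4-tribromo-6-isopropoxyphenoxy)benzoic acid | OC(=O)c1cccc(Oc2c(OC(C)C)cc(Br)c(Br)c2Br)c1O | intermediate |
| 17 | 5-bromo-2-hydroxy-3-(2,3,4-tribromo-6-isopropoxyphenoxy)benzoic acid | OC(=O)c1cc(Br)cc(Oc2c(OC(C)C)cc(Br)c(Br)c2Br)c1O | intermediate |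
| 18 | 2,4-dibromo-6-(2,3,4-tribromo-6-isopropoxyphenoxy)phenol | Oc1c(Br)cc(Br)cc1Oc1c(OC(C)C)cc(Br)c(Br)c1Br | intermediate |
| 19 | 1,2,3-tribromo-4-(3,5-dibromo-2-methoxyphenoxy)-5-isopropoxybenzene | COc1c(Br)cc(Br)cc1Oc1c(OC(C)C)cc(Br)c(Br)c1Br | intermediate |
| 20 | dichloro[3,4,5-tribromo-2-(3,5-dibromo-2-methoxyphenoxy)phenoxy]borane | COc1c(Br)cc(Br)cc1Oc1c(OB(Cl)Cl)cc(Br)c(Br)c1Br | intermediate |
| 21 | 3,4,5-tribromo-2-(3,5-dibromo-2-methoxyphenoxy)phenol (achiral) | COc1c(Br)cc(Br)cc1Oc1c(O)cc(Br)c(Br)c1Br | target |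

**Totals**
Total step count: 11. Longest linear sequence: 11 steps (1 → 21). Compounds 5, 8 and 11 are bought.

**Three steps most likely to fail**

Step 5 (Michael addition). Acrolein can polymerise under base, and adduct 12 still carries an acidic C–H, so a second addition is possible. The fallback sets out from 10 and comes back at 12. The conjugate addition is replaced by an acetoacetic ester alkylation with a masked aldehyde. Compound 10 is C-alkylated with 2-(2-bromoethyl)-1,3-dioxolane (K2CO3, NaI, DMF, 60 °C) to give ethyl 2-[2-(1,3-dioxolan-2-yl)ethyl]-3-oxo-4-(2,3,4-tribromo-6-isopropoxyphenoxy)butanoate F1. The acetal of F1 is then hydrolysed (1 M HCl, THF, 25 °C) to 12.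

Step 6 (aldol ring closure). Compound 12 may rest as its cyclic hemiacetal, dehydrate to a 4H-pyran or revert by retro-Michael reaction instead of closing the carbocycle. The fallback sets out from 10 and comes back at 15, so steps 5 to 7 are bypassed. Compound 10 is silylated twice (Me3SiOTf 2.3 equiv, Et3N 2.6 equiv, Et2O, 0 °C). This gives first ethyl 4-(2,3,4-tribromo-6-isopropoxyphenoxy)-3-(trimethylsilyloxy)but-2-enoate F2 and then 1-ethoxy-4-(2,3,4-tribromo-6-isopropoxyphenoxy)-1,3-bis(trimethylsilyloxy)buta-1,3-diene F3. F3 is condensed with 1,1,3,3-tetramethoxypropane (Me3SiOTf 0.3 equiv, CH2Cl2, −78 → 20 °C; then aq HCl). This formal [3+3] Mukaiyama aldol cyclocondensation (Chan–Brownbridge type) delivers 15 directly at the arene oxidation level.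

Step 9 (bromodecarboxylation). The ipso step may stall at 17, or forcing it may start to brominate ring B. The fallback sets out from 16 and comes back at 18, and it separates loss of CO2 from bromination. Compound 16 is heated in quinoline (200 °C, no metal) to give 2-(2,3,4-tribromo-6-isopropoxyphenoxy)phenol F4. F4 is then brominated (Br2 2.05 equiv, NaOAc, AcOH, 15 °C) para and then ortho to the OH, passing through 4-bromo-2-(2,3,4-tribromo-6-isopropoxyphenoxy)phenol F5, to give 18.

**Further compounds**
F1 | step 5 | ethyl 2-[2-(1,3-dioxolan-2-yl)ethyl]-3-oxo-4-(2,3,4-tribromo-6-isopropoxyphenoxy)butanoate (racemic) | CCOC(=O)C(CCC1OCCO1)C(=O)COc1c(OC(C)C)cc(Br)c(Br)c1Br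
F2 | step 6 | ethyl 4-(2,3,4-tribromo-6-isopropoxyphenoxy)-3-(trimethylsilyloxy)but-2-enoate (alkene geometry not controlled) | CCOC(=O)C=C(O[Si](C)(C)C)COc1c(OC(C)C)cc(Br)c(Br)c1Br
F3 | step 6 | 1-ethoxy-4-(2,3,4-tribromo-6-isopropoxyphenoxy)-1,3-bis(trimethylsilyloxy)buta-1,3-diene (alkene geometry not controlled) | CCOC(O[Si](C)(C)C)=CC(O[Si](C)(C)C)=COc1c(OC(C)C)cc(Br)c(Br)c1Br
F4 | step 9 | 2-(2,3,4-tribromo-6-isopropoxyphenoxy)phenol | Oc1ccccc1Oc1c(OC(C)C)cc(Br)c(Br)c1Br
F5 | step 9 | 4-bromo-2-(2,3,4-tribromo-6-isopropoxyphenoxy)phenol | Oc1ccc(Br)cc1Oc1c(OC(C)C)cc(Br)c(Br)c1Br
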